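**Retrosynthetic overview**
1. The γ-lactone is closed last from a C-7 hydroxy tert-butyl ester; the ten-membered ring is closed just before by C6–C7 bond formation, an electrochemical chromium-catalysed γ-chloroallylation of a C-7 aldehyde that also installs Cl, C-6, C-7 and the exocyclic alkene.
2. The open precursor comes from addition of a C-3 to C-6 (plus C-16) dienyllithium to a δ-lactone carbonyl (C-2), a 1,3-syn reduction at C-2, and a chelation-controlled propionate aldol at a C-8 ketone.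
3. Ring A is built first on a D-galactal-derived enone δ-lactone (C-2, C-1, C-10, C-9, C-8, C-7 are sugar C-1 to C-6): cuprate addition (C-10), α-methylation and α-formylation (C-1), allylboration (C-14), ring-closing metathesis, directed hydroboration (C-11).
4. The only purchased stereocentre that survives is C-9 (galactose C-4); every other centre is relayed from it.
5. Ring order: ring A, then the ten-membered ring, then the γ-lactone.

**Assumptions**
- Briarane numbering of the target (C-1 to C-20) is used for all intermediates; α means the face opposite the C-1 methyl group.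
- 6-O-(Triisopropylsilyl)-D-galactal is bought (it is one silylation from D-galactal).
- The C-5=C-6 chloroalkene is drawn as E throughout; the Z isomer formed alongside it in step 2 is carried on, because the allylchromium species of step 24 equilibrates.

**Route**

Step 1
Reactants: 1 1,3-bis(tert-butyldimethylsilyloxy)propan-2-one
Product: 2 1,3-bis(tert-butyldimethylsilyloxy)-2-(chloromethylidene)propane
Conditions: ClCH2PPh3Cl, NaN(SiMe3)2, THF, −78 → 0 °C
Reagents that add atoms: (chloromethyl)triphenylphosphonium chloride, ClC[P+](c1ccccc1)(c1ccccc1)c1ccccc1.[Cl-]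
Why: Wittig chloromethylenation of a symmetrical ketone, so only one alkene can form.

Step 2
Reactants: 2 1,3-bis(tert-butyldimethylsilyloxy)-2-(chloromethylidene)propane
Product: 3 (E)-2-(chloromethylidene)-3-(tert-butyldimethylsilyloxy)propan-1-ol
Conditions: HF·pyridine (0.6 equiv), pyridine, THF, 0 °C; recovered 2 recycled
Reagents that add atoms: none
Why: Statistical mono-desilylation of a bis-silyl ether; the alkene geometry created here is erased in step 24.

Step 3
Reactants: 3 (E)-2-(chloromethylidene)-3-(tert-butyldimethylsilyloxy)propan-1-ol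
Product: 4 (Z)-3-chloro-2-[(tert-butyldimethylsilyloxy)methyl]prop-2-enal
Conditions: Dess–Martin periodinane, CH2Cl2, 0 °C → rt
Reagents that add atoms: none
Why: Dess–Martin oxidation of a primary allylic alcohol to the enal without touching the vinyl chloride.

Step 4
Reactants: 4 (Z)-3-chloro-2-[(tert-butyldimethylsilyloxy)methyl]prop-2-enal
Product: 5 (1E,3E)-4-chloro-1-iodo-3-[(tert-butyldimethylsilyloxy)methyl]buta-1,3-diene
Conditions: CrCl2, CHI3, THF, 0 °C
Reagents that add atoms: iodoform, IC(I)I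
Why: Takai–Utimoto iodo-olefination gives the (E)-alkenyl iodide (future C-3=C-4) and leaves the vinyl chloride alone.

Step 5
Reactants: 6 6-O-(triisopropylsilyl)-D-galactal
Product: 7 3,4-di-O-(4-methoxybenzyl)-6-O-(triisopropylsilyl)-D-galactal
Conditions: NaH, 4-MeOC6H4CH2Cl, Bu4NI (cat.), DMF, 0 °C → rt
Reagents that add atoms: 4-methoxybenzyl chloride, COc1ccc(CCl)cc1
Why: Williamson etherification of both secondary hydroxyls; the O-4 ether later serves as the chelating group at C-9.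

Step 6
Reactants: 7 3,4-di-O-(4-methoxybenzyl)-6-O-(triisopropylsilyl)-D-galactal
Product: 8 (5R,6R)-5-(4-methoxybenzyloxy)-6-[(triisopropylsilyloxy)methyl]-5,6-dihydro-2H-pyran-2-one
Conditions: pyridinium chlorochromate C5H5NH[CrO3Cl] (3 equiv), NaOAc, 4 Å MS, ClCH2CH2Cl, 70 °C
Reagents that add atoms: pyridinium chlorochromate, [O-][Cr](=O)(=O)Cl.c1cc[nH+]cc1
Why: Chlorochromate oxidation of a glycal with allylic transposition (Ferrier-type, loss of the O-3 ether) gives the enone δ-lactone; sugar C-4 (future C-9) is untouched.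

Step 7
Reactants: 8 enone δ-lactone
Product: 10 1-methyl-10-isopropenyl δ-lactone, via bromomagnesium enolate 9 (not isolated)
Conditions: (CH2=CMe)2CuMgBr [from CH2=C(Me)MgBr and CuI], THF, −78 °C; then MeI, HMPA, −78 → −20 °C
Reagents that add atoms: bromomagnesium di(prop-1-en-2-yl)cuprate, C=C(C)[Cu-]C(C)=C.[Mg+]Br; iodomethane, CI
Why: Cuprate conjugate addition occurs anti to the adjacent 9-OPMB group (and the cis C-8 side chain), setting C-10, and the enolate is C-methylated anti to the new isopropenyl group.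

Step 8
Reactants: 10 1-methyl-10-isopropenyl δ-lactone
Product: 12 1-formyl-1-methyl-10-isopropenyl δ-lactone, via lithium enolate 11 (not isolated)
Conditions: LiN(i-Pr)2, THF, −78 °C; then HCO2Me, −78 → −40 °C
Reagents that add atoms: methyl formate, COC=O
Why: Claisen-type C-formylation of the planar enolate takes place anti to the C-10 isopropenyl group, setting the quaternary C-1 with the formyl carbon (C-14) trans to C-11.

Step 9
Reactants: 12 1-formyl-1-methyl-10-isopropenyl δ-lactone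
Product: 13 C-14 homoallylic alcohol
Conditions: CH2=CHCH2B(pin), PhMe, 40 °C
Reagents that add atoms: allylboronic acid pinacol ester, C=CCB1OC(C)(C)C(C)(C)O1
Why: Non-chelating allylboration follows the Cornforth/Felkin–Anh model (aldehyde C=O anti to the lactone C=O, allyl group entering past the methyl and anti to C-10), setting 14α-OH.

Step 10
Reactants: 13 C-14 homoallylic alcohol
Product: 14 ring A cyclohexene lactone
Conditions: second-generation Grubbs catalyst (5 mol %), CH2Cl2, 40 °C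
Reagents that add atoms: none
Why: Ring-closing metathesis of the isopropenyl and allyl groups closes ring A as the C-11=C-12 trisubstituted cyclohexene, trans-fused to the lactone.

Step 11
Reactants: 14 ring A cyclohexene lactone
Product: 16 12α,14α-diol lactone, via cyclic alkoxyborane 15 (not isolated)
Conditions: BH3·THF, THF, 0 °C → rt; then NaBO3·4H2O, THF/H2O
Reagents that add atoms: sodium perborate, [Na+].[Na+].O[B-]1(O)OO[B-](O)(O)OO1
Why: Hydroboration–oxidation is delivered from the α face (tethered through the 14-O-borane, opposite the axial C-1 methyl and the C-9 branch), placing H-11 α and hence the C-11 methyl β; C-12 is a temporary carbinol.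

Step 12
Reactants: 16 12α,14α-diol lactone
Product: 17 12-O-tert-butyldimethylsilyl lactone
Conditions: t-BuMe2SiCl, imidazole, DMF, 0 °C
Reagents that add atoms: tert-butyldimethylsilyl chloride, CC(C)(C)[Si](C)(C)Cl
Why: Selective silylation of the less hindered 12-OH; the neopentyl axial 14-OH next to the quaternary C-1 stays free.

Step 13
Reactants: 17 12-O-tert-butyldimethylsilyl lactone; 5 (1E,3E)-4-chloro-1-iodo-3-[(tert-butyldimethylsilyloxy)methyl]buta-1,3-diene
Product: 19 hydroxy dienone, via dienyllithium 18 (not isolated)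
Conditions: 17, LiN(SiMe3)2 (1.05 equiv), THF, −78 °C; 18 [from 5 (1.4 equiv), t-BuLi (2.8 equiv), Et2O, −78 °C] added; AcOH quench at −78 °C
Reagents that add atoms: none
Why: Iodine–lithium exchange and single addition of the alkenyllithium to the hindered lactone carbonyl (acyl substitution) forms C2–C3 as an enone and frees 8-OH; the low temperature suppresses retro-aldol of the 14-alkoxide.

Step 14
Reactants: 19 hydroxy dienone
Product: 20 2,8,14-triol
Conditions: Et2BOMe, THF/MeOH (4:1), −78 °C; NaBH4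
Reagents that add atoms: none
Why: Narasaka–Prasad reduction through the boron chelate of the 14-hydroxy ketone gives the 1,3-syn diol, setting 2α-OH.

Step 15
Reactants: 20 2,8,14-triol
Product: 21 2,14-cyclic orthobutyrate
Conditions: PrC(OMe)3, PPTS (cat.), CH2Cl2, rt
Reagents that add atoms: trimethyl orthobutyrate, CCCC(OC)(OC)OC
Why: Only the syn-1,3-diol can form the six-membered cyclic orthoester, which protects O-2 and O-14 and carries the future butanoyl carbon.

Step 16
Reactants: 21 2,14-cyclic orthobutyrate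
Product: 22 C-8 ketone
Conditions: Dess–Martin periodinane, pyridine, CH2Cl2, 0 °C → rt
Reagents that add atoms: none
Why: Buffered Dess–Martin oxidation of the only free secondary alcohol removes the sugar-derived C-8 stereocentre.

Step 17
Reactants: 22 C-8 ketone
Product: 23 aldol adduct
Conditions: EtCO2t-Bu, LiN(i-Pr)2, THF, −78 °C; MgBr2·OEt2; then 22, −78 °C
Reagents that add atoms: tert-butyl propanoate, CCC(=O)OC(C)(C)C
Why: Cram-chelate aldol addition (magnesium bridging the ketone and 9-OPMB, attack from the H-9 side) sets the tertiary C-8 carbinol, and the closed transition state of the (E)-enolate sets C-17.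

Step 18
Reactants: 23 aldol adduct
Product: 24 9-alcohol
Conditions: DDQ, CH2Cl2/pH 7 buffer (10:1), 0 °C
Reagents that add atoms: none
Why: Oxidative cleavage of the 4-methoxybenzyl ether under buffered conditions that spare the orthoester and the silyl ethers.

Step 19
Reactants: 24 9-alcohol
Product: 25 14-butanoate 2,9-diol
Conditions: PPTS (cat.), THF/H2O (10:1), 0 °C
Reagents that add atoms: water, O
Why: Mild orthoester hydrolysis is expected to follow the axial-ester rule: the hemiorthoester collapses to leave the acyl group on the axial ring oxygen O-14 and free the exocyclic allylic 2-OH.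

Step 20
Reactants: 25 14-butanoate 2,9-diol
Product: 26 2,9-diacetate
Conditions: Ac2O, DMAP, pyridine, CH2Cl2, rt
Reagents that add atoms: acetic anhydride, CC(=O)OC(C)=O
Why: Acetylation of both secondary alcohols; the tertiary 8-OH does not react.

Step 21
Reactants: 26 2,9-diacetate
Product: 27 7,12,16-triol
Conditions: HF·pyridine, THF, 0 °C → rt
Reagents that add atoms: none
Why: Global desilylation; the tert-butyl ester prevents premature lactonisation of the primary 7-OH.

Step 22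
Reactants: 27 7,12,16-triol
Product: 28 C-16 allylic bromide
Conditions: CBr4, PPh3, 2,6-lutidine, CH2Cl2, −20 °C
Reagents that add atoms: carbon tetrabromide, BrC(Br)(Br)Br
Why: Appel bromination is selective for the primary allylic alcohol over the neopentyl primary 7-OH and the secondary 12-OH.

Step 23
Reactants: 28 C-16 allylic bromide
Product: 29 keto aldehyde
Conditions: Dess–Martin periodinane, pyridine, CH2Cl2, 0 °C → rt
Reagents that add atoms: none
Why: Double Dess–Martin oxidation gives the C-7 aldehyde and the C-12 ketone under conditions that do not epimerise C-11.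

Step 24
Reactants: 29 keto aldehyde
Product: 31 target CNP0283653.2, via silyl ether 30 (not isolated)
Conditions: CrCl2 (20 mol %), Me3SiCl, Bu4NBr, DMF/THF (1:4), undivided cell, Al anode/Ni-foam cathode, 3 mA, 2.2 F mol−1, 2 mM (slow addition), rt; then CF3CO2H/CH2Cl2 (1:5), 0 °C
Reagents that add atoms: none
Why: Proposed new method: cathodic regeneration of divalent chromium from the silylated trivalent chromium alkoxide should make the Nozaki–Hiyama allylation catalytic; the γ-chloroallylchromium formed from the allylic bromide equilibrates to its E form and adds through a chair transition state (anti chlorohydrin, C-6) with Felkin–Anh attack on the α-quaternary aldehyde (C-7), closing the ten-membered ring and creating the exocyclic alkene, after which acid lactonises O-7 onto the tert-butyl ester; the closest known reactions are stoichiometric CrCl2 allylations with 1,3-dihalopropenes, CrCl2 closures of ten-membered carbocycles, and electrochemical chromium-catalysed Nozaki–Hiyama–Kishi couplings.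

**Compound list**
1 | 1,3-bis(tert-butyldimethylsilyloxy)propan-2-one | O=C(CO[Si](C)(C)C(C)(C)C)CO[Si](C)(C)C(C)(C)C | starting material
2 | 1,3-bis(tert-butyldimethylsilyloxy)-2-(chloromethylidene)propane | ClC=C(CO[Si](C)(C)C(C)(C)C)CO[Si](C)(C)C(C)(C)C | intermediate
3 | (E)-2-(chloromethylidene)-3-(tert-butyldimethylsilyloxy)propan-1-ol (Cl cis to CH2OH) | OC/C(CO[Si](C)(C)C(C)(C)C)=C\Cl | intermediate
4 | (Z)-3-chloro-2-[(tert-butyldimethylsilyloxy)methyl]prop-2-enal (Cl cis to CHO) | O=C/C(CO[Si](C)(C)C(C)(C)C)=C\Cl | intermediate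
5 | (1E,3E)-4-chloro-1-iodo-3-[(tert-butyldimethylsilyloxy)methyl]buta-1,3-diene (C-3 to C-6 and C-16) | I/C=C/C(CO[Si](C)(C)C(C)(C)C)=C\Cl | intermediate
6 | 6-O-(triisopropylsilyl)-D-galactal | CC(C)[Si](OC[C@H]1OC=C[C@@H](O)[C@H]1O)(C(C)C)C(C)C | starting material
7 | 3,4-di-O-(4-methoxybenzyl)-6-O-(triisopropylsilyl)-D-galactal | CC(C)[Si](OC[C@H]1OC=C[C@@H](OCc2ccc(OC)cc2)[C@H]1OCc3ccc(OC)cc3)(C(C)C)C(C)C | intermediate
8 | (5R,6R)-5-(4-methoxybenzyloxy)-6-[(triisopropylsilyloxy)methyl]-5,6-dihydro-2H-pyran-2-one (C-2 carbonyl, C-1=C-10, C-9 OPMB, C-8, C-7) | O=C1C=C[C@@H](OCc2ccc(OC)cc2)[C@@H](CO[Si](C(C)C)(C(C)C)C(C)C)O1 | intermediate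
9 | bromomagnesium enolate of the lactone after isopropenyl addition at C-10 (isopropenyl anti to 9-OPMB) | Br[Mg]OC1=C[C@H](C(C)=C)[C@@H](OCc2ccc(OC)cc2)[C@@H](CO[Si](C(C)C)(C(C)C)C(C)C)O1 | intermediate (not isolated)
10 | δ-lactone with C-10 isopropenyl anti to 9-OPMB and C-1 methyl anti to the isopropenyl group | O=C1[C@@H](C)[C@H](C(C)=C)[C@@H](OCc2ccc(OC)cc2)[C@@H](CO[Si](C(C)C)(C(C)C)C(C)C)O1 | intermediate
11 | lithium enolate of 10 | [Li+].[O-]C1=C(C)[C@H](C(C)=C)[C@@H](OCc2ccc(OC)cc2)[C@@H](CO[Si](C(C)C)(C(C)C)C(C)C)O1 | intermediate (not isolated)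
12 | δ-lactone with quaternary C-1 (methyl cis, formyl trans to the C-10 isopropenyl group) | O=C1[C@](C=O)(C)[C@H](C(C)=C)[C@@H](OCc2ccc(OC)cc2)[C@@H](CO[Si](C(C)C)(C(C)C)C(C)C)O1 | intermediate
13 | (14S)-homoallylic alcohol: 12 with the formyl group converted to CH(OH)CH2CH=CH2 | O=C1[C@]([C@@H](O)CC=C)(C)[C@H](C(C)=C)[C@@H](OCc2ccc(OC)cc2)[C@@H](CO[Si](C(C)C)(C(C)C)C(C)C)O1 | intermediate
14 | ring A cyclohexene (C-11=C-12, 14α-OH) trans-fused to the δ-lactone | O=C1O[C@H](CO[Si](C(C)C)(C(C)C)C(C)C)[C@H](OCc3ccc(OC)cc3)[C@H]2C(C)=CC[C@H](O)[C@]12C | intermediate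
15 | cyclic alkoxyborane bridging O-14 and C-12 on the α face | O=C1O[C@H](CO[Si](C(C)C)(C(C)C)C(C)C)[C@H](OCc4ccc(OC)cc4)[C@H]2[C@@H](C)[C@H]3C[C@H](O[BH]3)[C@]12C | intermediate (not isolated)
16 | 12α,14α-diol lactone with 11β-methyl | O=C1O[C@H](CO[Si](C(C)C)(C(C)C)C(C)C)[C@H](OCc3ccc(OC)cc3)[C@H]2[C@@H](C)[C@H](O)C[C@H](O)[C@]12C | intermediate
17 | 12-O-tert-butyldimethylsilyl ether of 16 (14-OH free) | O=C1O[C@H](CO[Si](C(C)C)(C(C)C)C(C)C)[C@H](OCc3ccc(OC)cc3)[C@H]2[C@@H](C)[C@H](O[Si](C)(C)C(C)(C)C)C[C@H](O)[C@]12C | intermediate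
18 | (1E,3E)-4-chloro-3-[(tert-butyldimethylsilyloxy)methyl]buta-1,3-dienyllithium | [Li]/C=C/C(CO[Si](C)(C)C(C)(C)C)=C\Cl | intermediate (not isolated)
19 | seco dienone: C-2 ketone conjugated to (3E)-C-3=C-4 and (5E)-C-5=C-6(Cl), 8-OH and 14-OH free, 9-OPMB, 7-OTIPS, 12-OTBS, 16-OTBS | CC(C)(C)[Si](C)(C)OCC(=C/Cl)/C=C/C(=O)[C@]1(C)[C@@H]([C@@H](OCc2ccc(OC)cc2)[C@H](O)CO[Si](C(C)C)(C(C)C)C(C)C)[C@@H](C)[C@H](O[Si](C)(C)C(C)(C)C)C[C@@H]1O | intermediate
20 | 2α,14α-syn-diol (2,8,14-triol) from 19 | CC(C)(C)[Si](C)(C)OCC(=C/Cl)/C=C/[C@@H](O)[C@]1(C)[C@@H]([C@@H](OCc2ccc(OC)cc2)[C@H](O)CO[Si](C(C)C)(C(C)C)C(C)C)[C@@H](C)[C@H](O[Si](C)(C)C(C)(C)C)C[C@@H]1O | intermediate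
21 | 2,14-O-(1-methoxybutylidene) cyclic orthoester of 20 (orthoester carbon unassigned) | CC(C)(C)[Si](C)(C)OCC(=C/Cl)/C=C/[C@H]1OC(CCC)(OC)O[C@H]2C[C@@H](O[Si](C)(C)C(C)(C)C)[C@H](C)[C@H]([C@@H](OCc3ccc(OC)cc3)[C@H](O)CO[Si](C(C)C)(C(C)C)C(C)C)[C@@]12C | intermediate
22 | C-8 ketone of 21 | CC(C)(C)[Si](C)(C)OCC(=C/Cl)/C=C/[C@H]1OC(CCC)(OC)O[C@H]2C[C@@H](O[Si](C)(C)C(C)(C)C)[C@H](C)[C@H]([C@@H](OCc3ccc(OC)cc3)C(=O)CO[Si](C(C)C)(C(C)C)C(C)C)[C@@]12C | intermediate
23 | aldol adduct: tertiary 8-OH, C-17 methyl and tert-butyl ester (C-18), configurations at C-8 and C-17 as in the target | CC(C)(C)[Si](C)(C)OCC(=C/Cl)/C=C/[C@H]1OC(CCC)(OC)O[C@H]2C[C@@H](O[Si](C)(C)C(C)(C)C)[C@H](C)[C@H]([C@@H](OCc3ccc(OC)cc3)[C@@](O)(CO[Si](C(C)C)(C(C)C)C(C)C)[C@@H](C)C(=O)OC(C)(C)C)[C@@]12C | intermediate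
24 | 9-alcohol (23 without the 4-methoxybenzyl group) | CC(C)(C)[Si](C)(C)OCC(=C/Cl)/C=C/[C@H]1OC(CCC)(OC)O[C@H]2C[C@@H](O[Si](C)(C)C(C)(C)C)[C@H](C)[C@H]([C@@H](O)[C@@](O)(CO[Si](C(C)C)(C(C)C)C(C)C)[C@@H](C)C(=O)OC(C)(C)C)[C@@]12C | intermediate
25 | 14-O-butanoyl 2,9-diol | CC(C)(C)[Si](C)(C)OCC(=C/Cl)/C=C/[C@@H](O)[C@]1(C)[C@@H]([C@@H](O)[C@@](O)(CO[Si](C(C)C)(C(C)C)C(C)C)[C@@H](C)C(=O)OC(C)(C)C)[C@@H](C)[C@H](O[Si](C)(C)C(C)(C)C)C[C@@H]1OC(=O)CCC | intermediate
26 | 2,9-di-O-acetyl-14-O-butanoyl tris-silyl ether | CC(C)(C)[Si](C)(C)OCC(=C/Cl)/C=C/[C@@H](OC(C)=O)[C@]1(C)[C@@H]([C@@H](OC(C)=O)[C@@](O)(CO[Si](C(C)C)(C(C)C)C(C)C)[C@@H](C)C(=O)OC(C)(C)C)[C@@H](C)[C@H](O[Si](C)(C)C(C)(C)C)C[C@@H]1OC(=O)CCC | intermediate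
27 | 7,12,16-triol | OCC(=C/Cl)/C=C/[C@@H](OC(C)=O)[C@]1(C)[C@@H]([C@@H](OC(C)=O)[C@@](O)(CO)[C@@H](C)C(=O)OC(C)(C)C)[C@@H](C)[C@H](O)C[C@@H]1OC(=O)CCC | intermediate
28 | C-16 allylic bromide (7-OH and 12-OH free) | BrCC(=C/Cl)/C=C/[C@@H](OC(C)=O)[C@]1(C)[C@@H]([C@@H](OC(C)=O)[C@@](O)(CO)[C@@H](C)C(=O)OC(C)(C)C)[C@@H](C)[C@H](O)C[C@@H]1OC(=O)CCC | intermediate
29 | C-7 aldehyde, C-12 ketone, C-16 allylic bromide | BrCC(=C/Cl)/C=C/[C@@H](OC(C)=O)[C@]1(C)[C@@H]([C@@H](OC(C)=O)[C@@](O)(C=O)[C@@H](C)C(=O)OC(C)(C)C)[C@@H](C)C(=O)C[C@@H]1OC(=O)CCC | intermediate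
30 | cyclised 7-O-trimethylsilyl ether tert-butyl ester (ten-membered ring, 6α-Cl, exocyclic C-5=C-16) | C=C1/C=C/[C@@H](OC(C)=O)[C@]2(C)[C@@H]([C@@H](OC(C)=O)[C@](O)([C@@H](C)C(=O)OC(C)(C)C)[C@@H](O[Si](C)(C)C)[C@H]1Cl)[C@@H](C)C(=O)C[C@@H]2OC(=O)CCC | intermediate (not isolated)
31 | CNP0283653.2, (1R,2R,6S,7R,8R,9R,10S,11R,14S,17R) in briarane numbering | C=C1/C=C/[C@@H](OC(C)=O)[C@]2(C)[C@@H]([C@@H](OC(C)=O)[C@]3(O)[C@@H](C)C(=O)O[C@H]3[C@H]1Cl)[C@@H](C)C(=O)C[C@@H]2OC(=O)CCC | target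

**Step count**
Total: 24 steps (4 for the dienyl iodide 5, 20 in the main line).
Longest linear sequence: 20 steps (6 to 31, steps 5 to 24).

**Three steps most likely to fail**

Step 24 (the proposed new step). The catalytic turnover, the γ versus α regiochemistry of the allylchromium, and the facial selectivity at the α-hydroxy aldehyde are all untested in a ten-membered ring closure. The fallback is known chemistry. Setting out from 29, the tertiary alcohol is silylated with N-(trimethylsilyl)imidazole to give the 8-O-trimethylsilyl keto aldehyde F1, which enforces non-chelated Felkin–Anh attack. F1 is cyclised with stoichiometric CrCl2 in THF at high dilution (the classical Nozaki–Hiyama allylation, precedented for ten-membered carbocycles) to the silylated cyclised hydroxy ester F2. CF3CO2H then removes the silyl group and lactonises, coming back to the route at 31.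

Step 19. The regiochemistry of orthoester opening rests on the axial-ester rule and could give the 2-butanoate instead. The fallback sets out from 23: the orthoester is hydrolysed and the resulting monobutanoate removed with K2CO3 in MeOH to give the 2,14-diol F3. The less hindered allylic 2-OH is acetylated selectively (Ac2O, 2,4,6-collidine, −20 °C) to the 2-acetate F4. The axial 14-OH is then butanoylated under forcing conditions ((PrCO)2O, DMAP) to the 2-acetate 14-butanoate F5, and DDQ removes the 4-methoxybenzyl group to give the 9-alcohol F6. Acetylation of F6 (Ac2O, DMAP) comes back to the route at 26.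

Step 6. The chlorochromate oxidation may attack the 4-methoxybenzyl ethers or fail to expel the O-3 ether. The fallback sets out from 7: iodohydroxylation (N-iodosuccinimide, aqueous MeCN) gives the 2-deoxy-2-iodo lactol F7, Dess–Martin oxidation gives the 2-iodo lactone F8, and zinc dust in AcOH/EtOH effects reductive β-elimination of the O-3 ether, coming back to the route at 8.

**Further compounds**
F1 | step 24 | 8-O-trimethylsilyl ether of keto aldehyde 29 | BrCC(=C/Cl)/C=C/[C@@H](OC(C)=O)[C@]1(C)[C@@H]([C@@H](OC(C)=O)[C@@](O[Si](C)(C)C)(C=O)[C@@H](C)C(=O)OC(C)(C)C)[C@@H](C)C(=O)C[C@@H]1OC(=O)CCC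
F2 | step 24 | cyclised 7-hydroxy 8-O-trimethylsilyl tert-butyl ester | C=C1/C=C/[C@@H](OC(C)=O)[C@]2(C)[C@@H]([C@@H](OC(C)=O)[C@](O[Si](C)(C)C)([C@@H](C)C(=O)OC(C)(C)C)[C@@H](O)[C@H]1Cl)[C@@H](C)C(=O)C[C@@H]2OC(=O)CCC
F3 | step 19 | 2,14-diol from 23 (9-OPMB retained) | CC(C)(C)[Si](C)(C)OCC(=C/Cl)/C=C/[C@@H](O)[C@]1(C)[C@@H]([C@@H](OCc2ccc(OC)cc2)[C@@](O)(CO[Si](C(C)C)(C(C)C)C(C)C)[C@@H](C)C(=O)OC(C)(C)C)[C@@H](C)[C@H](O[Si](C)(C)C(C)(C)C)C[C@@H]1O
F4 | step 19 | 2-O-acetyl 14-alcohol | CC(C)(C)[Si](C)(C)OCC(=C/Cl)/C=C/[C@@H](OC(C)=O)[C@]1(C)[C@@H]([C@@H](OCc2ccc(OC)cc2)[C@@](O)(CO[Si](C(C)C)(C(C)C)C(C)C)[C@@H](C)C(=O)OC(C)(C)C)[C@@H](C)[C@H](O[Si](C)(C)C(C)(C)C)C[C@@H]1O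
F5 | step 19 | 2-O-acetyl 14-O-butanoyl 9-O-(4-methoxybenzyl) ether | CC(C)(C)[Si](C)(C)OCC(=C/Cl)/C=C/[C@@H](OC(C)=O)[C@]1(C)[C@@H]([C@@H](OCc2ccc(OC)cc2)[C@@](O)(CO[Si](C(C)C)(C(C)C)C(C)C)[C@@H](C)C(=O)OC(C)(C)C)[C@@H](C)[C@H](O[Si](C)(C)C(C)(C)C)C[C@@H]1OC(=O)CCC
F6 | step 19 | 2-O-acetyl 14-O-butanoyl 9-alcohol | CC(C)(C)[Si](C)(C)OCC(=C/Cl)/C=C/[C@@H](OC(C)=O)[C@]1(C)[C@@H]([C@@H](O)[C@@](O)(CO[Si](C(C)C)(C(C)C)C(C)C)[C@@H](C)C(=O)OC(C)(C)C)[C@@H](C)[C@H](O[Si](C)(C)C(C)(C)C)C[C@@H]1OC(=O)CCC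
F7 | step 6 | 2-deoxy-2-iodo-3,4-di-O-(4-methoxybenzyl)-6-O-(triisopropylsilyl)-D-hexopyranose (C-1 and C-2 unassigned) | CC(C)[Si](OC[C@H]1OC(O)C(I)[C@@H](OCc2ccc(OC)cc2)[C@H]1OCc3ccc(OC)cc3)(C(C)C)C(C)C
F8 | step 6 | 2-deoxy-2-iodo-3,4-di-O-(4-methoxybenzyl)-6-O-(triisopropylsilyl)-D-hexono-1,5-lactone (C-2 unassigned) | CC(C)[Si](OC[C@H]1OC(=O)C(I)[C@@H](OCc2ccc(OC)cc2)[C@H]1OCc3ccc(OC)cc3)(C(C)C)C(C)C
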